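## The problem

Target 17 is a 1,4-benzoquinone whose single six-membered ring carries, in order, a carbonyl at C1, OMe at C2, H at C3, a carbonyl at C4, Me at C5 and an all-E C30 hexaprenyl chain at C6 (chain atoms C1' to C24'). It has no stereocentre, so the only stereochemical elements are five E trisubstituted olefins.

The chain has to be joined at C6, between C1=O and C5–Me. At the arene oxidation level the other free position, C3, lies between two oxygen substituents and is the site that electrophiles and directed metalation prefer.

The C2'=C3' olefin next to the ring is the fragile one: any allyl cation or π-allyl metal intermediate at C1' to C3' can erode its E geometry or give the branched isomer, and under acid the neighbouring quinol oxygen adds across it to close a chroman ring.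

The chain is not an article of commerce and must be built head to tail from C15 pieces. No olefin geometry can control another, so each has to be bought or set on its own and carried through without allylic transposition.

The quinone and its methoxy enone (a vinylogous ester, MeO–C2=C3–C4=O) do not survive strong nucleophiles, base or hot acid, so the ring should reach the quinone level in the last, mild step.

The feature that opens the plan is that C5 and C6, the carbons bearing methyl and chain, are adjacent and are the β- and α-carbons of the C1 carbonyl, while the other α-carbon, C2, is blocked and deactivated by its methoxy group and C4 carries oxygen. The ring therefore maps onto the quinone monoketal 12, in which a methyl nucleophile and the chain electrophile 10 can be placed on C5 and C6 in one operation.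

## Retrosynthesis

**17 ⇒ 14 (through 16 and 15).** No skeletal bond is cut. The C4 carbonyl is returned to a dimethyl ketal and C5 and C6 to sp3 carbons, so 17 is read as the oxidised, aromatised form of cyclohexenone 14. The neighbouring choice, staying at the arene level, exposes only an aryl C–H at C6 and a more reactive one at C3. The dearomatised form exposes C5 and C6 as the β- and α-carbons of an enone, with unambiguous polarity. The forward direction needs ketal hydrolysis, double enolisation to quinol 16 and a two-electron oxidation, all under mild conditions.

**14 ⇒ 12 + methyl (from Me2CuLi) + 10, through enolate 13.** The bonds C5–CH3 and C6–C1' are cut together. Cutting C6–C1' alone would require a C6 nucleophile that the arene does not offer selectively. Cutting ring bonds would require a chain-bearing vinyl metal that is hard to make. Here the precursors are a C9 achiral dienone, a methyl group and a linear allylic bromide, and the step creates the full substitution pattern of the ring. The forward reaction must add methyl 1,4 and at C5 rather than C3, alkylate the enolate on carbon at C6, and do so by direct SN2 displacement so that the 2'E olefin is untouched.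

**12 ⇒ 11.** The C4–OMe bond of the ketal is cut, which is an oxidative dearomatisation of the purchased phenol 11. The phenolic oxygen of 11 fixes which oxygen becomes the free carbonyl, namely C1, next to C2–OMe. A route through a quinone bis-ketal would leave that choice to a partial hydrolysis. The forward step must deliver methanol para, to C4, not ortho, to C2.

**10 ⇒ 9 ⇒ 7 ⇒ 2 + 5 (through 6 and 8).** After the functional-group changes C–Br to C–OH and C13'–H to C13'–SO2Tol, the chain is cut at C12'–C13', the CH2–CH2 bond between prenyl units 3 and 4. This central cut is preferred over the other CH2–CH2 links because both halves are then C15 farnesyl derivatives. The sulfonyl group is a traceless control element that fixes the nucleophilic site of the distal half at its C1. The forward coupling must be α-selective SN2, and the desulfonylation must leave the C14'=C15' olefin in place and E.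

**2 ⇒ 1 and 5 ⇒ 4 ⇒ 3.** Sulfone 2 comes from purchased farnesyl bromide 1 by C–S bond formation. Bromide 5 comes from purchased farnesyl acetate 3 by oxidation of its terminal E methyl group to 4 and exchange of OH for Br. The only new olefin geometry of the whole route, 10'E, is set here.

## Roads not taken

**Alternative 1:** the most obvious cut is C6–C1' alone at the arene level.
- Forward key step: 1,2,4-trimethoxy-5-methylbenzene A1 is lithiated, transmetalated with CuBr·SMe2 and allylated with 10 to give the hexaprenyl arene A2, which (NH4)2Ce(NO3)6 oxidises to 17.
- Why the chosen plan is better: in A1 the hydrogen to be replaced sits between Me and OMe, while the other ring hydrogen sits between two OMe groups. Directed lithiation goes to the latter, and electrophilic halogenation is drawn the same way by two ortho oxygens. The route therefore needs blocking or relay steps before the coupling. The chosen plan turns the same C2 methoxy group from a misdirecting group into the element that shuts C3 down.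

**Alternative 2:** the same bond is made as in the presumed biosynthesis, by electrophilic prenyl transfer to an electron-rich ring.
- Forward key step: Friedel-Crafts alkylation of 2-methoxy-5-methylbenzene-1,4-diol A3 with alcohol 9 and BF3·OEt2 to give quinol 16, then oxidation.
- Why the chosen plan is better: the reaction runs through the C1' to C3' allyl cation. This erodes the 2'E geometry, allows attack through C3', lets the quinol oxygen close a chroman ring, and can start cyclisation of the polyene. C3 competes with C6 as before. The enolate alkylation of the chosen plan is a direct SN2 displacement with no cationic intermediate.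

**Alternative 3:** the ring bonds C1–C6 and C4–C5 are cut, so that the quinone ring is closed between a C4 half and a C2 half.
- Forward key step: the vinyllithium from iodide A5 adds to the C2 carbonyl of 3-methoxycyclobut-3-ene-1,2-dione A4 to give cyclobutenone A6. Heating opens the four-membered ring to a dienylketene that closes by 6π electrocyclisation to quinol 16 (Moore rearrangement), regiospecifically.
- Why the chosen plan is better: A5 would have to come from 10 through a propynyl coupling and a hydroiodination of an unsymmetrical dialkyl alkyne that has no element to control its regiochemistry. Several extra steps would be spent on the C30 material, to build ring atoms C1 to C4 that a purchased phenol already holds.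

Key step: step 8

Remark: (2E,6E)-farnesyl bromide 1, (2E,6E)-farnesyl acetate 3 and 2,4-dimethoxyphenol 11 are taken as purchased, isomerically pure materials. "Hexaprenyl" means the (2E,6E,10E,14E,18E)-3,7,11,15,19,23-hexamethyltetracosa-2,6,10,14,18,22-hexaen-1-yl group, and ring atoms keep the numbering C1 to C6 given above.

## Route

**Step 1**
Reactants: 1 (2E,6E)-farnesyl bromide
Product: 2 (2E,6E)-farnesyl p-tolyl sulfone
Conditions: TolSO2Na, DMF, rt
Reagents that add atoms: sodium p-toluenesulfinate, Cc1ccc(cc1)S(=O)[O-].[Na+]
Why: SN2 S-alkylation of the sulfinate by the primary allylic bromide (sulfone synthesis); the soft sulfur end attacks C1 without allylic transposition, so both olefins keep their E geometry.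

**Step 2**
Reactants: 3 (2E,6E)-farnesyl acetate
Product: 4 (2E,6E,10E)-12-hydroxy-3,7,11-trimethyldodeca-2,6,10-trien-1-yl acetate
Conditions: SeO2 (cat.), t-BuOOH, salicylic acid (cat.), CH2Cl2, rt
Reagents that add atoms: SeO2, O=[Se]=O (delivers the oxygen atom); tert-butyl hydroperoxide, CC(C)(C)OO (restores SeO2)
Why: SeO2-catalysed allylic oxidation (Riley oxidation, ene reaction then [2,3]-sigmatropic shift) should attack the terminal, most electron-rich olefin, remote from the deactivating acetate. It oxidises the methyl group trans to the chain, which sets the 10E geometry.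

**Step 3**
Reactants: 4 (2E,6E,10E)-12-hydroxy-3,7,11-trimethyldodeca-2,6,10-trien-1-yl acetate
Product: 5 (2E,6E,10E)-12-bromo-3,7,11-trimethyldodeca-2,6,10-trien-1-yl acetate
Conditions: CBr4, PPh3, CH2Cl2, −20 °C
Reagents that add atoms: tetrabromomethane, BrC(Br)(Br)Br
Why: Appel reaction; bromide displaces the oxyphosphonium group at the primary allylic carbon by SN2 under neutral conditions that leave the acetate and the olefins alone, and the low temperature suppresses SN2' transposition.

**Step 4**
Reactants: 2 (2E,6E)-farnesyl p-tolyl sulfone; 5 (2E,6E,10E)-12-bromo-3,7,11-trimethyldodeca-2,6,10-trien-1-yl acetate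
Product: 7 (2E,6E,10E,14E,18E)-3,7,11,15,19,23-hexamethyl-13-(4-methylbenzenesulfonyl)tetracosa-2,6,10,14,18,22-hexaen-1-yl acetate (racemic at C13), via lithiated sulfone 6 (not isolated)
Conditions: n-BuLi, THF, −78 °C; then 5, −78 → −40 °C
Reagents that add atoms: none
Why: Allyl sulfone alkylation (Biellmann coupling): the sulfonyl-stabilised anion 6 reacts at its α-carbon with the primary allylic bromide by SN2, which joins the halves head to tail and moves no olefin. At −78 °C alkylation should outrun attack on the acetate; the new stereocentre C13 is racemic and is removed in step 5.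

**Step 5**
Reactants: 7 C30 sulfone acetate
Product: 9 all-E-hexaprenol, (2E,6E,10E,14E,18E)-3,7,11,15,19,23-hexamethyltetracosa-2,6,10,14,18,22-hexaen-1-ol, via lithium alkoxide 8 (not isolated)
Conditions: LiBHEt3 (excess), THF, 0 °C; then PdCl2(dppp) (cat., dppp = Ph2P(CH2)3PPh2), 0 °C → rt
Reagents that add atoms: none
Why: LiBHEt3 first cleaves the acetate to alkoxide 8, which a zerovalent palladium catalyst cannot ionise. The catalyst formed from PdCl2(dppp) then ionises only the allylic sulfone, and hydride is delivered to the less substituted terminus C13 of the π-allyl complex (palladium-catalysed reductive desulfonylation), so the 14,15-olefin should stay in place and E.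

**Step 6**
Reactants: 9 all-E-hexaprenol
Product: 10 all-E-hexaprenyl bromide, (2E,6E,10E,14E,18E)-1-bromo-3,7,11,15,19,23-hexamethyltetracosa-2,6,10,14,18,22-hexaene
Conditions: PBr3, Et2O, 0 °C
Reagents that add atoms: phosphorus tribromide, BrP(Br)Br
Why: Bromination of a primary allylic alcohol through its phosphite ester with SN2 attack of bromide at C1, the standard conversion of polyprenols; at 0 °C the 2E geometry should be kept. The bromide is used crude in step 8.

**Step 7**
Reactants: 11 2,4-dimethoxyphenol
Product: 12 2,4,4-trimethoxycyclohexa-2,5-dien-1-one
Conditions: PhI(OAc)2, MeOH, 0 °C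
Reagents that add atoms: methanol, CO
Why: Oxidative dearomatisation of a p-methoxyphenol with a hypervalent iodine reagent: after ligand exchange at iodine and two-electron oxidation, methanol captures the phenoxonium ion at C4, para to the oxygen, where the 4-methoxy group stabilises the charge. The phenol oxygen becomes the C1 carbonyl next to C2–OMe.

**Step 8**
Reactants: 12 2,4,4-trimethoxycyclohexa-2,5-dien-1-one (in excess); 10 all-E-hexaprenyl bromide (limiting)
Product: 14 trans-2,4,4-trimethoxy-5-methyl-6-hexaprenylcyclohex-2-en-1-one, racemic (5S,6S)/(5R,6R), via lithium enolate 13 (not isolated)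
Conditions: MeLi, CuI, Et2O, 0 °C (gives Me2CuLi); 12, −78 °C; then 10, THF/DMPU, −78 → −20 °C
Reagents that add atoms: lithium dimethylcuprate, [Li+].C[Cu-]C (made in the flask from methyllithium, [Li]C, and CuI)
Why: The reaction type is the tandem cuprate conjugate addition and enolate C-alkylation of a cyclic enone (vicinal difunctionalisation), here run on a quinone monoketal. Me2CuLi forms a π-complex with the C5=C6 enone of 12 and transfers methyl to C5, giving the regiodefined lithium enolate 13 (O–C1=C6). The C2=C3 enone is an α-methoxy enone whose β-carbon C3 receives electron density from the methoxy oxygen, so C3 should stay untouched, and the soft cuprate should not add to the carbonyl. Enolate 13 has a single nucleophilic carbon, C6, because the other α-position C2 is a fully substituted sp2 carbon. It is alkylated there by the primary allylic bromide 10 in an SN2 reaction that passes through neither an allyl cation nor a π-allyl metal, so the 2'E geometry and the linear connectivity are kept. No ring is closed. The two new stereocentres C5 and C6 are set under substrate control, the chain entering anti to the C5 methyl group (trans, racemic); both become sp2 in step 9, so their configuration does not matter. The selectivities needed are 1,4 over 1,2 and C5 over C3 addition (secured by the cuprate and by C2–OMe), C over O and SN2 over SN2' alkylation (lithium enolate, primary allylic bromide, DMPU), and mono- over dialkylation (10 is the limiting component and the remaining C6–H sits on a flanked tertiary carbon).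

**Step 9**
Reactants: 14 trans-2,4,4-trimethoxy-5-methyl-6-hexaprenylcyclohex-2-en-1-one
Product: 17 2-methoxy-5-methyl-6-hexaprenyl-1,4-benzoquinone (6-methoxy-3-methyl-2-hexaprenylcyclohexa-2,5-diene-1,4-dione), via ene-dione 15 (not isolated), via quinol 16 (not isolated)
Conditions: AcOH/THF/H2O, rt; then PhI(OAc)2, MeCN/H2O, 0 °C
Reagents that add atoms: water, O
Why: The C4 ketal is allylic and its cation is stabilised through C3 by the C2 methoxy group, so dilute acid should hydrolyse it to ene-dione 15, which enolises twice to the aromatic quinol 16 (ketal hydrolysis and tautomerisation). PhI(OAc)2 then removes two electrons and two protons to give the quinone, far faster than it touches isolated olefins.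

## Compound list

1 | (2E,6E)-1-bromo-3,7,11-trimethyldodeca-2,6,10-triene (farnesyl bromide) | BrC/C=C(\C)CC/C=C(\C)CCC=C(C)C | starting material
2 | 1-methyl-4-{[(2E,6E)-3,7,11-trimethyldodeca-2,6,10-trien-1-yl]sulfonyl}benzene (farnesyl p-tolyl sulfone) | Cc1ccc(cc1)S(=O)(=O)C/C=C(\C)CC/C=C(\C)CCC=C(C)C | intermediate
3 | (2E,6E)-3,7,11-trimethyldodeca-2,6,10-trien-1-yl acetate (farnesyl acetate) | CC(=O)OC/C=C(\C)CC/C=C(\C)CCC=C(C)C | starting material
4 | (2E,6E,10E)-12-hydroxy-3,7,11-trimethyldodeca-2,6,10-trien-1-yl acetate | CC(=O)OC/C=C(\C)CC/C=C(\C)CC/C=C(\C)CO | intermediate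
5 | (2E,6E,10E)-12-bromo-3,7,11-trimethyldodeca-2,6,10-trien-1-yl acetate | CC(=O)OC/C=C(\C)CC/C=C(\C)CC/C=C(\C)CBr | intermediate
6 | lithiated sulfone, lithium salt of the C1 carbanion of 2 (not isolated) | [Li+].Cc1ccc(cc1)S(=O)(=O)[CH-]/C=C(\C)CC/C=C(\C)CCC=C(C)C | intermediate
7 | (2E,6E,10E,14E,18E)-3,7,11,15,19,23-hexamethyl-13-(4-methylbenzenesulfonyl)tetracosa-2,6,10,14,18,22-hexaen-1-yl acetate, racemic at C13 | CC(=O)OC/C=C(\C)CC/C=C(\C)CC/C=C(\C)CC(S(=O)(=O)c1ccc(C)cc1)/C=C(\C)CC/C=C(\C)CCC=C(C)C | intermediate
8 | lithium alkoxide of the 13-sulfonyl hexaprenol formed from 7 (not isolated) | [Li+].[O-]C/C=C(\C)CC/C=C(\C)CC/C=C(\C)CC(S(=O)(=O)c1ccc(C)cc1)/C=C(\C)CC/C=C(\C)CCC=C(C)C | intermediate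
9 | (2E,6E,10E,14E,18E)-3,7,11,15,19,23-hexamethyltetracosa-2,6,10,14,18,22-hexaen-1-ol (all-E-hexaprenol) | OC/C=C(\C)CC/C=C(\C)CC/C=C(\C)CC/C=C(\C)CC/C=C(\C)CCC=C(C)C | intermediate
10 | (2E,6E,10E,14E,18E)-1-bromo-3,7,11,15,19,23-hexamethyltetracosa-2,6,10,14,18,22-hexaene (all-E-hexaprenyl bromide) | BrC/C=C(\C)CC/C=C(\C)CC/C=C(\C)CC/C=C(\C)CC/C=C(\C)CCC=C(C)C | intermediate
11 | 2,4-dimethoxyphenol | COc1ccc(O)c(OC)c1 | starting material
12 | 2,4,4-trimethoxycyclohexa-2,5-dien-1-one | COC1=CC(OC)(OC)C=CC1=O | intermediate
13 | lithium enolate (O–C1=C6) of 2,4,4-trimethoxy-5-methylcyclohex-2-en-1-one, racemic (not isolated) | [Li+].[O-]C1=CC(C)C(OC)(OC)C=C1OC | intermediate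
14 | trans-2,4,4-trimethoxy-5-methyl-6-hexaprenylcyclohex-2-en-1-one, racemic, (5S,6S) enantiomer drawn | COC1=CC(OC)(OC)[C@@H](C)[C@H](C/C=C(\C)CC/C=C(\C)CC/C=C(\C)CC/C=C(\C)CC/C=C(\C)CCC=C(C)C)C1=O | intermediate
15 | trans-2-methoxy-5-methyl-6-hexaprenylcyclohex-2-ene-1,4-dione, racemic (not isolated) | COC1=CC(=O)[C@@H](C)[C@H](C/C=C(\C)CC/C=C(\C)CC/C=C(\C)CC/C=C(\C)CC/C=C(\C)CCC=C(C)C)C1=O | intermediate
16 | 2-hexaprenyl-6-methoxy-3-methylbenzene-1,4-diol (not isolated) | COc1cc(O)c(C)c(C/C=C(\C)CC/C=C(\C)CC/C=C(\C)CC/C=C(\C)CC/C=C(\C)CCC=C(C)C)c1O | intermediate
17 | 2-[(2E,6E,10E,14E,18E)-3,7,11,15,19,23-hexamethyltetracosa-2,6,10,14,18,22-hexaen-1-yl]-6-methoxy-3-methylcyclohexa-2,5-diene-1,4-dione | COC1=CC(=O)C(C)=C(C/C=C(\C)CC/C=C(\C)CC/C=C(\C)CC/C=C(\C)CC/C=C(\C)CCC=C(C)C)C1=O | target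

## Step count and least certain steps

Total: 9 steps. Longest linear sequence: 7 steps (3 → 4 → 5 → 7 → 9 → 10 → 14 → 17; steps 2, 3, 4, 5, 6, 8, 9).

**Step 8 (key step).** Most likely to go wrong:
- electron transfer from the cuprate to the dienone, followed by loss of a ketal methoxide and re-aromatisation instead of methyl transfer;
- slow C-alkylation of the hindered, copper-associated enolate, which gives time for proton exchange and a second alkylation, for O-alkylation, and for methyl transfer from the residual methylcopper to the bromide;
- partial addition at C3, which is less likely.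

Fallback, known chemistry with a different bond-forming logic, setting out from 10 and returning at 17: the sodium salt of purchased 2-methoxy-5-methylphenol F1 (NaH, toluene) is C-allylated by 10 at its only free ortho position, between the oxygen and the methyl group, to give 2-hexaprenyl-6-methoxy-3-methylphenol F2. The free para position of F2 is then oxidised with (KSO3)2NO in buffered aqueous acetone (Teuber oxidation) to give 17.

**Step 9.** Most likely to go wrong:
- loss of methanol from the ketal by elimination instead of hydrolysis;
- acid-promoted addition of the C1 hydroxyl of the quinol across the 2',3'-olefin (chroman ring closure);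
- hydrolysis of the C2 enol ether.

Fallback, setting out from 14 and returning at 17: the elimination is made the intended path under aprotic, amine-buffered conditions. TMSOTf and Et3N in CH2Cl2 at −78 °C silylate the ketone, ionise the ketal and remove H-5, and aqueous work-up gives 2-hexaprenyl-4,6-dimethoxy-3-methylphenol F3. F3 is then converted into 17 by oxidative demethylation with PhI(OAc)2 in MeCN/H2O at 0 °C, water entering para to the phenol oxygen.

**Step 5.** Most likely to go wrong:
- hydride delivery to the more substituted allyl terminus (transposition of the 14,15-olefin);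
- syn/anti isomerisation of the π-allyl palladium complex (erosion of the 14E geometry);
- ionisation of the allylic acetate before it is cleaved (loss of the C1 oxygen).

Fallback, setting out from 7 and returning at 9: the acetate is removed first with K2CO3 in MeOH to give the hydroxy sulfone F4. The C–S bond is then cleaved by electron transfer with Li in EtNH2 at −78 °C (dissolving-metal desulfonylation), which involves no allyl metal complex, to give 9.

## Further compounds

F1 | step 8 | 2-methoxy-5-methylphenol (purchased) | COc1ccc(C)cc1O
F2 | step 8 | 2-hexaprenyl-6-methoxy-3-methylphenol | COc1ccc(C)c(C/C=C(\C)CC/C=C(\C)CC/C=C(\C)CC/C=C(\C)CC/C=C(\C)CCC=C(C)C)c1O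
F3 | step 9 | 2-hexaprenyl-4,6-dimethoxy-3-methylphenol | COc1cc(OC)c(C)c(C/C=C(\C)CC/C=C(\C)CC/C=C(\C)CC/C=C(\C)CC/C=C(\C)CCC=C(C)C)c1O
F4 | step 5 | (2E,6E,10E,14E,18E)-3,7,11,15,19,23-hexamethyl-13-(4-methylbenzenesulfonyl)tetracosa-2,6,10,14,18,22-hexaen-1-ol, racemic | OC/C=C(\C)CC/C=C(\C)CC/C=C(\C)CC(S(=O)(=O)c1ccc(C)cc1)/C=C(\C)CC/C=C(\C)CCC=C(C)C
A1 | alternative 1 | 1,2,4-trimethoxy-5-methylbenzene | Cc1cc(OC)c(OC)cc1OC
A2 | alternative 1 | 1-hexaprenyl-2,3,5-trimethoxy-6-methylbenzene | Cc1c(C/C=C(\C)CC/C=C(\C)CC/C=C(\C)CC/C=C(\C)CC/C=C(\C)CCC=C(C)C)c(OC)c(OC)cc1OC
A3 | alternative 2 | 2-methoxy-5-methylbenzene-1,4-diol | COc1cc(O)c(C)cc1O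
A4 | alternative 3 | 3-methoxycyclobut-3-ene-1,2-dione | COC1=CC(=O)C1=O
A5 | alternative 3 | (2E,5E,9E,13E,17E,21E)-3-iodo-6,10,14,18,22,26-hexamethylheptacosa-2,5,9,13,17,21,25-heptaene | C/C=C(/I)C/C=C(\C)CC/C=C(\C)CC/C=C(\C)CC/C=C(\C)CC/C=C(\C)CCC=C(C)C
A6 | alternative 3 | 4-hydroxy-3-methoxy-4-[(2E,5E,9E,13E,17E,21E)-6,10,14,18,22,26-hexamethylheptacosa-2,5,9,13,17,21,25-heptaen-3-yl]cyclobut-2-en-1-one, racemic | COC1=CC(=O)C1(O)/C(=C/C)C/C=C(\C)CC/C=C(\C)CC/C=C(\C)CC/C=C(\C)CC/C=C(\C)CCC=C(C)C
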